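The data are simulated for an exercise; noise was put on by code.

The ratio I follow is the time one flask takes to reach a given share of its charge, divided by the time a flask of smaller charge takes to reach the same share. I call it the stretch, s.

| flask | starting material | product | time |
|---|---|---|---|
| noon | 0.200 M |  |  |
| autumn | 0.200 M | 0.100 M |  |
| winter | 0.400 M |  |  |
| dusk | 0.500 M |  | 52 min |

| run | time / min | [product] / M |
|---|---|---|
| noon run | 6.5 | 0.0246 |
| noon run | 13 | 0.0515 |
| noon run | 20 | 0.0778 |
| noon run | 26 | 0.0942 |
| noon run | 32 | 0.1124 |
| noon run | 39 | 0.1310 |
| noon run | 46 | 0.1470 |
| noon run | 52 | 0.1562 |
| autumn run | 6.5 | 0.1249 |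
| autumn run | 13 | 0.1470 |
| autumn run | 20 | 0.1748 |
| autumn run | 26 | 0.1981 |
| autumn run | 32 | 0.2105 |
| autumn run | 39 | 0.2316 |
| autumn run | 46 | 0.2445 |
| autumn run | 52 | 0.2560 |
| winter run | 6.5 | 0.0349 |
| winter run | 13 | 0.0762 |
| winter run | 20 | 0.1190 |
| winter run | 26 | 0.1503 |
| winter run | 32 | 0.1828 |
| winter run | 39 | 0.2152 |
| winter run | 46 | 0.2459 |
| winter run | 52 | 0.2663 |

(standard deviation of a reading: 0.002 M)

- how the opening rate goes with [starting material] round the charge of the noon run: the exponent of the rate at two percent of starting material gone to product (one fixed amount of product, the same in the runs compared)
- product in the dusk run at 52 min, as a share of the starting material charged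

- Overall: starting material -> product.
- Constant volume, constant temperature.
- Readings of a species count what is bound in complexes too.
- An order is taken over about fifteen percent of the charge, up and down.

The two ends are easy. With a first-order rate, k[starting material] with rate constant k, the share made by a given time does not depend on the charge, so s is one. With a constant rate, the time grows with the charge, so doubling the charge makes s two. I join the ends by a power, s = (charge ratio)^e, where e is nought at the first end and one at the other, and one minus e is the apparent order over the course.

Comparing equal shares asks that product leaves the rate alone. The autumn run, less its added product, has made 0.1560 M at 52 min, and the noon run has made 0.1562 M, a gap smaller than the scatter.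

The winter run has made 66.6% of its charge at 52 min. Between its readings the noon run reaches that share at 39.9 min. So s reads 1.30, the stretch for doubling the charge, and e reads 0.381.

For the dusk charge, s becomes 1.42, so its 52 min counts as 36.7 min on the noon curve. There the noon run stands at 0.125 M, and I commit to a share of 62.4% for the dusk run.

The stretch describes whole courses, so for the opening I take the winter reading over the noon reading at 6.5 min, amounts made by one time rather than rates at one amount of product, and that ratio reads as an exponent of 0.505, give or take 0.144.

The forecast gives 0.6 and 61%, on the ground that “this looks like partial saturation rather than first order”. My exponent is lower and my share higher.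

The flask gives an exponent of 0.47 and a dusk share of 62.1%.

starting material ⇌ intermediate (0.2280 min⁻¹, 0.5334 min⁻¹); intermediate → product (0.1650 min⁻¹); starting material → product (0.02754 min⁻¹); 2 starting material ⇌ idle substrate dimer, settled at all times (20.70 M⁻¹) At the fixed amount of product, the winter rate over the noon rate is 1.4, and the forecast's exponent stands higher. On the noon curve 62.1% falls at 36.4 min, so the dusk stretch is 1.43 against the 1.42 reckoned. For the winter run, the noon quarter time 12.8 min multiplied by 1.30 gives 16.6 min, and the winter run's own quarter time is 16.7 min.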